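**Strategy**

The 2-aryloxy-1,4-naphthoquinone is not coupled on as a finished unit but grown on the 4-oxygen of the naphthoate. Its quinone ring is cut into three pieces: a phenyl-bearing carbene carbon (C4), the two carbons of an aryl ethynyl ether (C3, C2) and one carbonyl ligand (C1). A Dötz benzannulation of (CO)5Cr=C(OMe)Ph with the 4-O-ethynyl ether of methyl 1,4-dihydroxy-3-prenyl-2-naphthoate joins them and closes the ring by electrocyclisation between C1 and the ortho carbon C8a; oxidative work-up gives the quinone. The step exploits the 1,2,4-oxygen pattern of the quinone ring, in which C1=O, C2–OAr and C4=O map onto CO, the ynol ether oxygen and the carbene methoxy group.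

Key step: step 5

Assumption: methyl 1,4-dihydroxy-2-naphthoate (1) is taken as a catalogue compound. Quinone numbering: C1 is the carbonyl next to the aryloxy carbon C2, and C8a is the ring-fusion carbon bonded to C1.

**Route**

Step 1
Reactants: 1 methyl 1,4-dihydroxynaphthalene-2-carboxylate; 2 2-methylbut-3-en-2-ol
Product: 3 methyl 1,4-dihydroxy-3-(3-methylbut-2-en-1-yl)naphthalene-2-carboxylate
Conditions: BF3·OEt2 (0.3 equiv), dioxane, rt, Ar
Reagents that add atoms: none
Why: Friedel–Crafts prenylation: BF3 ionises the tertiary allylic alcohol to the dimethylallyl cation, which should be captured at its primary terminus by C3, the only free position of the hydroquinone ring (ortho to the 4-hydroxyl), as in the alkylation of naphthohydroquinones with allylic alcohols.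

Step 2
Reactants: 3 methyl 1,4-dihydroxy-3-(3-methylbut-2-en-1-yl)naphthalene-2-carboxylate; 4 trichloroethylene
Product: 5 methyl 4-{[(E)-1,2-dichloroethenyl]oxy}-1-hydroxy-3-(3-methylbut-2-en-1-yl)naphthalene-2-carboxylate
Conditions: K2CO3 (1.5 equiv), Cl2C=CHCl (1.3 equiv), degassed DMF, 70 °C, Ar
Reagents that add atoms: none
Why: Trans addition of a phenoxide to dichloroacetylene formed in situ from trichloroethylene gives the E-dichlorovinyl ether; the 4-hydroxyl should react because the 1-hydroxyl is hydrogen-bonded to the ester and its phenoxide is a weakly nucleophilic vinylogous carboxylate.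

Step 3
Reactants: 5 methyl 4-{[(E)-1,2-dichloroethenyl]oxy}-1-hydroxy-3-(3-methylbut-2-en-1-yl)naphthalene-2-carboxylate
Product: 7 methyl 4-(ethynyloxy)-1-hydroxy-3-(3-methylbut-2-en-1-yl)naphthalene-2-carboxylate, via dilithiated ynol ether 6 (not isolated)
Conditions: n-BuLi (3.2 equiv), THF, −78 → −40 °C; sat. aq NH4Cl, −78 °C; Et3N-deactivated silica, used at once
Reagents that add atoms: none
Why: Greene-type ynol ether synthesis: after deprotonation of the phenol, n-BuLi removes the vinyl hydrogen, β-elimination of LiCl gives the chloroethynyl ether and chlorine–lithium exchange gives acetylide 6, which is protonated on work-up; at −78 °C the ester should be protected by its two ortho substituents and the adjacent lithium phenoxide.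

Step 4
Reactants: 8 hexacarbonylchromium, Cr(CO)6; 9 phenyllithium
Product: 11 pentacarbonyl[methoxy(phenyl)methylidene]chromium, (CO)5Cr=C(OMe)Ph (zerovalent chromium), via lithium acylchromate 10 (not isolated)
Conditions: PhLi, Et2O, 0 °C → rt; then Me3OBF4, CH2Cl2, 0 °C
Reagents that add atoms: trimethyloxonium tetrafluoroborate, C[O+](C)C.F[B-](F)(F)F
Why: Fischer carbene synthesis: PhLi adds to a carbonyl ligand of Cr(CO)6 to give acylchromate 10, whose oxygen is methylated by the hard electrophile Me3OBF4.

Step 5
Reactants: 7 methyl 4-(ethynyloxy)-1-hydroxy-3-(3-methylbut-2-en-1-yl)naphthalene-2-carboxylate; 11 pentacarbonyl[methoxy(phenyl)methylidene]chromium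
Product: 13 rubioncolin C, via methoxynaphthol 12 (not isolated)
Conditions: 11 (1.1 equiv), slow addition of 7, THF (0.05 M), 50 °C, Ar; then (NH4)2Ce(NO3)6 in portions (about 5 equiv, until 12 is consumed), MeCN–H2O, 0 °C
Reagents that add atoms: water, O
Why: Dötz benzannulation: loss of one CO from 11, coordination and insertion of ynol ether 7 into the Cr=C bond, CO insertion to an η4-vinylketene and 6π electrocyclisation join the ketene carbon to the ortho carbon of the phenyl ring, and tautomerisation gives the Cr(CO)3-bound naphthol 12, which (NH4)2Ce(NO3)6 demetalates and oxidises to the quinone with loss of methanol. The closest known reactions are the benzannulations of aryl(methoxy)carbene complexes of chromium with terminal alkynes and with alkynyl ethers, followed by oxidative work-up to 1,4-naphthoquinones. The one ring closed is the six-membered quinone ring (C1 to C4, C4a, C8a), by a 6π-electrocyclic (formally 3+2+1) closure at C1–C8a. No stereocentre is formed. The step needs the insertion regiochemistry that puts the aryloxy carbon next to the CO-derived carbon, which the polarisation of the ynol ether (nucleophilic CH terminus adds to the electrophilic carbene carbon) and the size difference between H and aryloxy should both secure. It also needs the oxidation to stop at the new ring, which should hold because the trioxygenated naphthol of 12 is far more electron-rich than the ester-bearing, hydrogen-bonded naphthol of the other half and the oxidant is dosed.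

**Compound list**

1 | methyl 1,4-dihydroxynaphthalene-2-carboxylate | COC(=O)c1cc(O)c2ccccc2c1O | starting material
2 | 2-methylbut-3-en-2-ol | CC(C)(O)C=C | starting material
3 | methyl 1,4-dihydroxy-3-(3-methylbut-2-en-1-yl)naphthalene-2-carboxylate | COC(=O)c1c(CC=C(C)C)c(O)c2ccccc2c1O | intermediate
4 | trichloroethylene | ClC=C(Cl)Cl | starting material
5 | methyl 4-{[(E)-1,2-dichloroethenyl]oxy}-1-hydroxy-3-(3-methylbut-2-en-1-yl)naphthalene-2-carboxylate | COC(=O)c1c(CC=C(C)C)c(O/C(Cl)=C\Cl)c2ccccc2c1O | intermediate
6 | dilithiated ynol ether (lithium acetylide and lithium naphtholate of 7) | COC(=O)c1c(CC=C(C)C)c(OC#C[Li])c2ccccc2c1O[Li] | intermediate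
7 | methyl 4-(ethynyloxy)-1-hydroxy-3-(3-methylbut-2-en-1-yl)naphthalene-2-carboxylate | COC(=O)c1c(CC=C(C)C)c(OC#C)c2ccccc2c1O | intermediate
8 | hexacarbonylchromium, Cr(CO)6 | O=C=[Cr](=C=O)(=C=O)(=C=O)(=C=O)=C=O | starting material
9 | phenyllithium | [Li]c1ccccc1 | starting material
10 | lithium pentacarbonyl(benzoyl)chromate, (CO)5Cr=C(OLi)Ph | [Li+].[O-]C(c1ccccc1)=[Cr](=C=O)(=C=O)(=C=O)(=C=O)=C=O | intermediate
11 | pentacarbonyl[methoxy(phenyl)methylidene]chromium, (CO)5Cr=C(OMe)Ph | COC(c1ccccc1)=[Cr](=C=O)(=C=O)(=C=O)(=C=O)=C=O | intermediate
12 | methyl 1-hydroxy-4-[(1-hydroxy-4-methoxynaphthalen-2-yl)oxy]-3-(3-methylbut-2-en-1-yl)naphthalene-2-carboxylate (formed in part as its Cr(CO)3 complex) | COC(=O)c1c(CC=C(C)C)c(Oc2cc(OC)c3ccccc3c2O)c2ccccc2c1O | intermediate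
13 | rubioncolin C, methyl 4-[(1,4-dioxo-1,4-dihydronaphthalen-2-yl)oxy]-1-hydroxy-3-(3-methylbut-2-en-1-yl)naphthalene-2-carboxylate | COC(=O)c1c(CC=C(C)C)c(OC2=CC(=O)c3ccccc3C2=O)c2ccccc2c1O | target

**Count**

Total steps: 5. Longest linear sequence: 4 steps (1, 2, 3, 5); step 4 is a one-step side branch.

**Steps most likely to fail**

Step 5. Possible failures as processes:
- Alkyne insertion may stall at the heteroatom-stabilised aryloxy(vinyl)carbene stage, or the ynol ether may oligomerise on the metal.
- The vinylcarbene may cyclopropanate the pendant prenyl double bond, or cyclise without CO insertion.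
- During oxidation, water may attack the phenoxonium ion at C2 instead of C4, with loss of the aryloxy group, or the oxidation may run on into the second naphthol.

Fallback: set out from 3 and join it to commercial 2-bromo-1,4-naphthoquinone by addition–elimination (K2CO3, DMF, rt, Ar). The 4-phenoxide should displace bromide and give 13 directly. This gives up the ring construction and uses only well-known quinone substitution chemistry.

Step 3. Possible failures as processes: competing addition of n-BuLi to the methyl ester, incomplete chlorine–lithium exchange, and hydration or polymerisation of the ynol ether during work-up.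

Fallback: set out from 3 and avoid alkyllithium altogether. Treatment with KH and cis-1,2-dichloroethylene in THF (chloroacetylene formed in situ, trans addition of the 4-phenoxide) should give methyl 4-{[(Z)-2-chloroethenyl]oxy}-1-hydroxy-3-(3-methylbut-2-en-1-yl)naphthalene-2-carboxylate F1. Dehydrochlorination of F1 with the non-nucleophilic amide LiN(iPr)2 (3.2 equiv, THF, −78 → −20 °C) should give the same acetylide 6, and protonation returns to the route at 7.

Step 1. Possible failures as processes: acid-catalysed cyclisation of the new prenyl group onto the 4-hydroxyl (chroman formation), O-alkylation or double alkylation, and air oxidation of the hydroquinone.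

Fallback: set out from 1 and bring in the prenyl group by a sigmatropic route.
- O-Alkylation of the 4-hydroxyl with 3-chloro-3-methylbut-1-yne (K2CO3, KI, acetone, reflux) should give methyl 1-hydroxy-4-[(2-methylbut-3-yn-2-yl)oxy]naphthalene-2-carboxylate F2.
- Semihydrogenation (H2, Pd on CaCO3 poisoned with Pb(OAc)2, quinoline, EtOAc) should give methyl 1-hydroxy-4-[(2-methylbut-3-en-2-yl)oxy]naphthalene-2-carboxylate F3.
- Warming F3 in toluene (80–110 °C) should trigger the aromatic Claisen [3,3] rearrangement to the only free ortho position C3. The 1,1-dimethylallyl group is delivered as the linear prenyl group, and the route is rejoined at 3.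

**Further compounds**

F0 | step 5 | none | none
F1 | step 3 | methyl 4-{[(Z)-2-chloroethenyl]oxy}-1-hydroxy-3-(3-methylbut-2-en-1-yl)naphthalene-2-carboxylate | COC(=O)c1c(CC=C(C)C)c(O/C=C\Cl)c2ccccc2c1O
F2 | step 1 | methyl 1-hydroxy-4-[(2-methylbut-3-yn-2-yl)oxy]naphthalene-2-carboxylate | COC(=O)c1cc(OC(C)(C)C#C)c2ccccc2c1O
F3 | step 1 | methyl 1-hydroxy-4-[(2-methylbut-3-en-2-yl)oxy]naphthalene-2-carboxylate | COC(=O)c1cc(OC(C)(C)C=C)c2ccccc2c1O
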